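How slow is this flask? Very slow: in the birch run solid Z still stands at 97.0% after 10.0 min, and G reads 0%.

- birch: Z 0.80 M; E 0.88 M; J 0.48 M; run made earlier
- flask: Z 0.80 M; E 0.880 M; J 0.240 M; time 30 min

birch run (percent of the Z charged)

| time / min | G / % | Z / % |
|---|---|---|
| 0.667 | 0 | 99.6 |
| 1.33 | 0 | 98.9 |
| 2.00 | 0 | 99.4 |
| 3.00 | 0 | 97.4 |
| 5.00 | 0.3 | 98.1 |
| 10.0 | 0 | 97.0 |

(readings scatter by 0.5 percentage points)

- the numbers in the tables scatter with a standard deviation of 0.5 percentage points
- at the start none of Z is in solution
- a reading or a percentage of G counts all its forms, free or not
- no earlier run changes the charge of J; that part of a forecast is a guess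

- how much G the flask holds at 30 min, in percent of the Z charged
- how much Z the flask holds at 30 min, in percent of the Z charged (only what is still solid)

What do you carry from that run? The birch run reads 0.00240 M/min for the solid-loss rate, the molar amount of Z leaving the solid per minute. I treat it as zero order in solid Z: a set amount per minute, however much solid lies there.

What does it give at 30 min? It gives 0.0720 M gone, so by my reckoning the flask holds 91.0% Z.

That rests on one reading, doesn't it? Yes. A reading scatters by 0.5 percentage points, and stretching from 10.0 min to 30 min stretches that to 1.5 points.

Does the rate stay steady? That is an assumption. Z has lost 3 points while G reads 0%, so what left the solid is in a form not read. As that form collects, the rate of G should climb, and the solid-loss rate may drift.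

And the J? The flask has half the birch J, and no run shows what that does.

The forecast gave 1.5% G and 91% Z, reasoning “If dissolution stays steady”. My Z comes from the same reading, so the match is no check. For G I take the forecast's figure.

The flask gives 2.99% G and 87.6% Z, so Z stands 3.4 points below my reckoning, more than the stretched scatter of 1.5 points.

    D + E ⇌ X, settled at all times (K = 1.03 /M)
    X → G (k = 0.0537 /min)
    J + X → L (k = 0.240 /M/min)
    Z ⇌ D, rate k4*(cs4 - [D]) while solid is left; crystals form when [D] > cs4 (solubility = 0.260 M, k = 0.0136 /min)
    Q ⇌ G, rate k5*(cs5 - [G]) while solid is left; crystals form when [G] > cs5 (solubility = 0.510 M, k = 1.69 /min)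

The flask lost 0.0991 M of solid, a solid-loss rate of 0.00330 M/min, more than the birch reading of 0.00240 M/min. In percent of the Z charged, that loss stands as 3.47% D, 2.89% X, 3.04% L and 2.99% G. A later reading would test the forecast's G: with all amounts held, G in the flask has moved 5 points by 58.8 min. Spread over the 1.4 M of Z in the neighbour flask, the same loss is 7.08%, which puts Z at 92.9%. The neighbour flask holds 92.9% Z at 30.0 min, a loss of 0.0994 M.

The runs are calculated with made-up constants.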